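I start from 23.7%, the poison share of this flask: [impurity] at the start divided by the [enzyme] charged. It says what part of the enzyme is lost as spent catalyst if each impurity takes one enzyme. The impurity is the smaller charge, so it is the limiting reagent of that loss.

- Monday's: substrate 2.0 × 10⁻⁴ M (fed, over 3.0 s); enzyme 0.08 mol%; impurity 0.019 µM; run made earlier
- flask: substrate 2.0 × 10⁻⁴ M (fed, over 3.0 s); enzyme 0.04 mol%; impurity 0.019 µM; time 2.5 min

Monday's run (percent of the substrate charged)

| time / s | target / % |
|---|---|
| 10.0 | 16 |
| 12.0 | 21 |
| 20.0 | 38 |
| 25.0 | 45 |
| 30.0 | 58 |

(readings scatter by 1.5 percentage points)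

* amount of target in percent of the substrate charged, at 30 s, 80 s and 2.5 min

- the earlier runs were read with a standard deviation of 1.5 percentage points
- steps that have been proposed: substrate + enzyme -> target + enzyme; enzyme + impurity -> spent catalyst; 2 enzyme <-> resting dimer
- no earlier run changes the charge of enzyme; that part of a forecast is a guess

Monday's run carried twice the enzyme with the same impurity, so its poison share is 11.9%. Its target climbs nearly straight, by 0.0210 s⁻¹ of the charge between 10.0 s and 30.0 s. Folding both shares in, the enzyme left in this flask is 0.433 of Monday's, and a rate that follows the enzyme left falls by that factor.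

Is one number enough? I think not. The resting dimer is a proposed step, and if enzyme pairs up strongly, the rate follows the square root, 0.658. No earlier run changes the enzyme charge, so the choice between them is a guess. I take the middle on a logarithmic scale, 0.533. Counting from the middle of the feed, that gives 31.9% at 30 s. The same line gives 87.9% at 80 s, beyond the 58% Monday shows, so that figure carries the line past its readings. The line meets the whole charge at 90.8 s, before 2.5 min.

The forecast, reading that “the catalyst looks saturated”, gives 28%, 72% and 97%, and at 30 s it stands below my figure.

The flask gives 33.3% at 30 s, 77.0% at 80 s and 98.2% at 2.5 min.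

    substrate + enzyme → target + enzyme, rate k1*[substrate]*[enzyme]/(1 + ([substrate]/Km1)) (0.0736 mM, k = 1.19 × 10⁶ M⁻¹ s⁻¹)
    enzyme + impurity → spent catalyst (k = 2.46 × 10⁸ M⁻¹ s⁻¹)
    2 enzyme ⇌ resting dimer, settled at all times (K = 8.10 × 10⁶ M⁻¹)

At 0.0500 min, with impurity at 0% of its charge, spent catalyst in the flask stands at 23.8% of the catalyst charged, while the poison share of 23.7% came from the charges. Put to use once more, Monday's share of 11.9% reckons 0.141 µM of enzyme outside spent catalyst in Monday's run, against 0.0610 µM reckoned for the flask, a ratio of 0.433, while the flask's target at 30 s is 0.574 of Monday's reading.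

The earlier runs and the new flask are calculated with constants of no real substance; scatter was added.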